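**Plan**

1. Retrosynthesis: the C7 carbinol of the benzoxepine is taken back to a ketone, so the bond from C6 to the linker CH2 becomes the Cα=Cβ bond of an enone. It is cut by a Horner–Wadsworth–Emmons union of aldehyde 17 (hydroazulene plus both linker carbons) with β-keto phosphonate 22 (acyclic diepoxide). The O1–C2 and C5a–C6 bonds of the benzoxepine are then cut together as one epoxide-opening cascade.
2. Enabling feature: benzoxepine C6 is α and the linker CH2 is β to the ketone latent in C7(OH)Me. Hydroazulene C5 carries CH2–C next to the C6=C7 alkene, a γ,δ-unsaturated carbonyl (Claisen) retron. One Claisen therefore gives exactly the aldehyde the olefination needs, and the enone fixes which enol ether ends the cascade.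
3. Forward, hydroazulene: (S)-linalool → cyclopentenol by ring-closing metathesis → Ireland–Claisen (C3a, quaternary C4) → Z-enoate → diazoketone → cyclopropanation closes the seven-membered ring → ring-opening hydration (C1 carbinol) → CBS reduction and Claisen (C5 and side chain).
4. Forward, benzoxepine: (E)-geranylacetone → Shi diepoxide → phosphonate 22 → union → 1,4-hydrosilylation and cascade (oxepane, then cyclohexanone) → MeMgBr, desilylation, oxidation.
5. Stereochemistry: the linalool centre is relayed to C3a, C8a and C1 by suprafacial and tether-directed events; C7 and C5 come from the CBS reduction and its Claisen transfer. C9a and C5a come from the Shi epoxides (inversion at C5a), C6 is thermodynamic (α to the ketone), and C7 arises by equatorial methyl addition.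

Key step: step 15

Assumption: (S)-(+)-linalool of high enantiomeric purity and isomerically pure (E)-geranylacetone are purchased; locants below are hydroazulene C1–C8a (C1 carbinol, C4 CMe2, C5 side chain) and benzoxepine O1–C9a.

**Route**

Step 1
Reactants: 1 (S)-(+)-linalool
Product: 2 (S)-1-methylcyclopent-2-en-1-ol
Conditions: second-generation Grubbs catalyst RuCl2(=CHPh)(PCy3)(H2IMes) (1 mol %), CH2Cl2, 40 °C
Reagents that add atoms: none
Why: Ring-closing metathesis of the 1,6-diene should expel isobutene and leave the tertiary carbinol centre untouched, so the purchased stereocentre becomes the allylic C–O centre of the ring.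

Step 2
Reactants: 2 (S)-1-methylcyclopent-2-en-1-ol
Product: 3 (S)-1-methylcyclopent-2-en-1-yl 2-methylpropanoate
Conditions: (iPrCO)2O, Et3N, DMAP (cat.), CH2Cl2, 40 °C
Reagents that add atoms: isobutyric anhydride, CC(C)C(=O)OC(=O)C(C)C
Why: DMAP-catalysed acyl transfer (Steglich-type acylation) should esterify the tertiary allylic alcohol under basic conditions that do not ionise the C–O bond.

Step 3
Reactants: 3 (S)-1-methylcyclopent-2-en-1-yl 2-methylpropanoate
Product: 6 2-methyl-2-[(1R)-3-methylcyclopent-2-en-1-yl]propan-1-ol, via silyl ketene acetal 4 (not isolated), via trimethylsilyl ester 5 (not isolated)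
Conditions: LiN(iPr)2, Me3SiCl, Et3N, THF, −78 → 60 °C; then LiAlH4, 0 °C
Reagents that add atoms: none
Why: Ireland–Claisen rearrangement: the suprafacial [3,3] shift through a boat-like transition state should turn the C–O centre of 3 into the C–C centre of 6 (future C3a) on the same ring face while forming the quaternary gem-dimethyl carbon (future C4), and the silyl ester is reduced in the same flask.

Step 4
Reactants: 6 2-methyl-2-[(1R)-3-methylcyclopent-2-en-1-yl]propan-1-ol
Product: 7 2-methyl-2-[(1R)-3-methylcyclopent-2-en-1-yl]propanal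
Conditions: Dess–Martin periodinane, NaHCO3, CH2Cl2, 0 → 23 °C
Reagents that add atoms: none
Why: Dess–Martin oxidation of a neopentyl primary alcohol should stop cleanly at the non-enolisable aldehyde.

Step 5
Reactants: 7 2-methyl-2-[(1R)-3-methylcyclopent-2-en-1-yl]propanal
Product: 8 methyl (2Z)-2,4-dimethyl-4-[(1R)-3-methylcyclopent-2-en-1-yl]pent-2-enoate
Conditions: (CF3CH2O)2P(O)CH(CH3)CO2Me, KN(SiMe3)2, 18-crown-6, THF, −78 °C
Reagents that add atoms: methyl 2-[bis(2,2,2-trifluoroethoxy)phosphoryl]propanoate, COC(=O)C(C)P(=O)(OCC(F)(F)F)OCC(F)(F)F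
Why: Still–Gennari olefination: fast, irreversible elimination from the electron-poor phosphonate adduct should give the Z-trisubstituted enoate, the geometry that later lets the chain reach the ring alkene.

Step 6
Reactants: 8 methyl (2Z)-2,4-dimethyl-4-[(1R)-3-methylcyclopent-2-en-1-yl]pent-2-enoate
Product: 9 (2Z)-2,4-dimethyl-4-[(1R)-3-methylcyclopent-2-en-1-yl]pent-2-enoic acid
Conditions: LiOH, THF/MeOH/H2O, 50 °C; then 1 M HCl
Reagents that add atoms: lithium hydroxide, [Li+].[OH-]
Why: Saponification should proceed without Z→E isomerisation because the β-carbon carries a quaternary substituent that blocks conjugate addition–elimination.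

Step 7
Reactants: 9 (2Z)-2,4-dimethyl-4-[(1R)-3-methylcyclopent-2-en-1-yl]pent-2-enoic acid
Product: 11 (3Z)-1-diazo-3,5-dimethyl-5-[(1R)-3-methylcyclopent-2-en-1-yl]hex-3-en-2-one, via acid chloride 10 (not isolated)
Conditions: Me2C=C(Cl)NMe2, CH2Cl2, 0 °C; then CH2N2 (excess), Et2O, 0 °C
Reagents that add atoms: diazomethane, C=[N+]=[N-]
Why: Neutral acid chloride formation with the α-chloroenamine avoids acid-promoted alkene isomerisation, and acylation of diazomethane (first stage of the Arndt–Eistert sequence) should give the α′-diazo enone.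

Step 8
Reactants: 11 (3Z)-1-diazo-3,5-dimethyl-5-[(1R)-3-methylcyclopent-2-en-1-yl]hex-3-en-2-one
Product: 12 tricyclic cyclopropyl enone (1,4,4,6-tetramethyl-2,3,3a,4,8,8a-hexahydroazulen-7(1H)-one with an extra C1–C8 bond; cyclopropane C1–C8–C8a cis to the C3a–C4 bond)
Conditions: Rh2(OAc)4 (1 mol %), CH2Cl2, 23 °C, slow addition
Reagents that add atoms: none
Why: Intramolecular cyclopropanation by the rhodium carbenoid: the Z-alkene and the gem-dimethyl group hold the carbenoid over the electron-rich ring alkene, and the tether at the future C3a forces addition to its own face, so the seven-membered ring should close with a cis ring fusion.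

Step 9
Reactants: 12 tricyclic cyclopropyl enone
Product: 13 (1R,3aR,8aR)-1-hydroxy-1,4,4,6-tetramethyl-2,3,3a,4,8,8a-hexahydroazulen-7(1H)-one
Conditions: HClO4 (aq., cat.), THF/H2O, 23 °C
Reagents that add atoms: water, O
Why: Acid-catalysed homoconjugate addition of water to the cyclopropyl ketone (strain-driven ring opening): the exocyclic C8–C1 bond overlaps best with the carbonyl π-system and leads to a tertiary cation, so it should cleave, and water should enter at C1 with inversion, on the face of the ring-fusion hydrogens.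

Step 10
Reactants: 13 (1R,3aR,8aR)-1-hydroxy-1,4,4,6-tetramethyl-2,3,3a,4,8,8a-hexahydroazulen-7(1H)-one
Product: 14 (1R,3aR,8aR)-1,4,4,6-tetramethyl-1-(triethylsilyloxy)-2,3,3a,4,8,8a-hexahydroazulen-7(1H)-one
Conditions: Et3SiOTf, 2,6-lutidine, CH2Cl2, −78 → 0 °C
Reagents that add atoms: triethylsilyl trifluoromethanesulfonate, CC[Si](CC)(CC)OS(=O)(=O)C(F)(F)F
Why: Silyl triflate silylation should protect the hindered tertiary alcohol for the organometallic and Lewis-acid steps that follow.

Step 11
Reactants: 14 (1R,3aR,8aR)-1,4,4,6-tetramethyl-1-(triethylsilyloxy)-2,3,3a,4,8,8a-hexahydroazulen-7(1H)-one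
Product: 15 (1R,3aR,7S,8aR)-1,4,4,6-tetramethyl-1-(triethylsilyloxy)-1,2,3,3a,4,7,8,8a-octahydroazulen-7-ol
Conditions: (R)-2-methyl-CBS-oxazaborolidine (20 mol %), BH3·SMe2, THF, −30 °C
Reagents that add atoms: none
Why: Corey–Bakshi–Shibata reduction: with the α-methyl alkenyl branch as the large group, the (R)-catalyst should deliver hydride to the carbonyl face that carries the ring-fusion hydrogens (also the convex face of the cis-fused bicycle), giving the (7S) allylic alcohol.

Step 12
Reactants: 15 (1R,3aR,7S,8aR)-1,4,4,6-tetramethyl-1-(triethylsilyloxy)-1,2,3,3a,4,7,8,8a-octahydroazulen-7-ol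
Product: 17 2-[(1R,3aR,5S,8aR)-1,4,4,6-tetramethyl-1-(triethylsilyloxy)-1,2,3,3a,4,5,8,8a-octahydroazulen-5-yl]acetaldehyde, via allyl vinyl ether 16 (not isolated)
Conditions: Hg(OAc)2 (cat.), ethyl vinyl ether, reflux; then PhMe, 180 °C, sealed tube
Reagents that add atoms: ethyl vinyl ether, C=COCC
Why: Mercury-catalysed transvinylation followed by Claisen rearrangement: the suprafacial [3,3] shift should transfer the C7–O configuration to C5, placing CH2CHO on the hindered carbon next to quaternary C4 and moving the alkene to C6=C7 as in the target.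

Step 13
Reactants: 18 (E)-geranylacetone
Product: 19 4-[(2R,3R)-3-{2-[(2R)-3,3-dimethyloxiran-2-yl]ethyl}-3-methyloxiran-2-yl]butan-2-one
Conditions: D-fructose-derived Shi ketone (30 mol %), KHSO5 (as Oxone), K2CO3, Na2B4O7 buffer, Bu4NHSO4, MeCN/(MeO)2CH2/H2O, 0 °C
Reagents that add atoms: potassium peroxymonosulfate, [K+].[O-]S(=O)(=O)OO
Why: Shi asymmetric epoxidation: the chiral dioxirane should epoxidise both trisubstituted alkenes in the same sense through the spiro transition state, giving the (R,R)- and (R)-epoxides under catalyst control.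

Step 14
Reactants: 19 4-[(2R,3R)-3-{2-[(2R)-3,3-dimethyloxiran-2-yl]ethyl}-3-methyloxiran-2-yl]butan-2-one
Product: 22 diethyl {4-[(2R,3R)-3-{2-[(2R)-3,3-dimethyloxiran-2-yl]ethyl}-3-methyloxiran-2-yl]-2-oxobutyl}phosphonate, via lithium enolate 20 (not isolated), via keto phosphonite 21 (not isolated)
Conditions: LiN(iPr)2, THF, −78 °C; then ClP(OEt)2, −78 → 0 °C; then air
Reagents that add atoms: diethyl chlorophosphite, CCOP(Cl)OCC; dioxygen, O=O
Why: Kinetic deprotonation at the methyl group, C-phosphinylation of the enolate by the trivalent phosphorus chloride and air oxidation (enolate–chlorophosphite route to β-keto phosphonates) should place the phosphonate on the methyl-derived carbon without touching the epoxides.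

Step 15
Reactants: 17 2-[(1R,3aR,5S,8aR)-1,4,4,6-tetramethyl-1-(triethylsilyloxy)-1,2,3,3a,4,5,8,8a-octahydroazulen-5-yl]acetaldehyde; 22 diethyl {4-[(2R,3R)-3-{2-[(2R)-3,3-dimethyloxiran-2-yl]ethyl}-3-methyloxiran-2-yl]-2-oxobutyl}phosphonate
Product: 23 (4E)-1-[(2R,3R)-3-{2-[(2R)-3,3-dimethyloxiran-2-yl]ethyl}-3-methyloxiran-2-yl]-6-[(1R,3aR,5S,8aR)-1,4,4,6-tetramethyl-1-(triethylsilyloxy)-1,2,3,3a,4,5,8,8a-octahydroazulen-5-yl]hex-4-en-3-one
Conditions: LiCl, iPr2NEt, MeCN, 23 °C
Reagents that add atoms: none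
Why: Horner–Wadsworth–Emmons olefination under Masamune–Roush conditions: the lithium-chelated carbanion of 22 adds to the aldehyde of 17 and the oxaphosphetane collapses by syn-elimination of diethyl phosphate to the E-enone, so the bond between the future benzoxepine C6 and the linker CH2 is made as the σ-bond of a C=C. The closest known reaction type is the union of β-keto phosphonates with base-sensitive aldehydes by LiCl and an amine base. No ring is closed and no stereocentre is created, and the alkene geometry is not carried forward because the double bond is reduced in step 16. The selectivity needed is one of site: the ketone must be joined through the α-carbon that will sit next to quaternary C5a, which enolisation of the finished bicyclic ketone would not give (it goes to C8), and here the phosphonate installed on the methyl-derived carbon of 19 makes that carbon the only nucleophile. The mild base should leave both epoxides, the silyl ether and the aldehyde (no α-stereocentre) intact. The enone formed is the latent, regiodefined enol ether that terminates the cascade, so one convergent event joins the C16 and C13 halves and settles the regiochemistry of all later ring formation.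

Step 16
Reactants: 23 (4E)-enone from step 15
Product: 25 (3R,5aR,6R,9aR)-2,2,5a-trimethyl-6-{2-[(1R,3aR,5S,8aR)-1,4,4,6-tetramethyl-1-(triethylsilyloxy)-1,2,3,3a,4,5,8,8a-octahydroazulen-5-yl]ethyl}-3-(trimethylsilyloxy)octahydro-1-benzoxepin-7(2H)-one, via triethylsilyl enol ether 24 (not isolated)
Conditions: RhCl(PPh3)3 (2 mol %), Et3SiH, PhMe, 50 °C; then Me3SiOTf, 2,6-di-tert-butyl-4-methylpyridine, CH2Cl2, −78 °C; aq. NaHCO3
Reagents that add atoms: trimethylsilyl trifluoromethanesulfonate, C[Si](C)(C)OS(=O)(=O)C(F)(F)F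
Why: 1,4-Hydrosilylation gives the single regioisomeric silyl enol ether, and the Lewis-acid-triggered epoxide-opening cascade (oxacyclisation then Mukaiyama-type carbacyclisation) should form the oxepane by attack of the internal epoxide oxygen on the silylated terminal epoxide and then the cyclohexanone by anti attack of the enol ether on the epoxonium carbon (inversion at C5a, retention at C9a, trans fusion from the E-derived epoxide), with C6, α to the ketone, settling equatorial (DBU equilibration if needed).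

Step 17
Reactants: 25 bicyclic ketone from step 16
Product: 26 (3R,5aR,6R,7S,9aR)-2,2,5a,7-tetramethyl-6-{2-[(1R,3aR,5S,8aR)-1,4,4,6-tetramethyl-1-(triethylsilyloxy)-1,2,3,3a,4,5,8,8a-octahydroazulen-5-yl]ethyl}-3-(trimethylsilyloxy)decahydro-1-benzoxepin-7-ol
Conditions: MeMgBr, CeCl3, THF, −78 → 0 °C
Reagents that add atoms: methylmagnesium bromide, C[Mg]Br
Why: Organocerium 1,2-addition: the axial C5a methyl blocks axial approach (1,3-diaxial), so the methyl group should enter equatorially and give the axial (7S) tertiary alcohol, while the weakly basic reagent spares the epimerisable C6 centre.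

Step 18
Reactants: 26 bis-silyl ether from step 17
Product: 27 (3R,5aR,6R,7S,9aR)-6-{2-[(1R,3aR,5S,8aR)-1-hydroxy-1,4,4,6-tetramethyl-1,2,3,3a,4,5,8,8a-octahydroazulen-5-yl]ethyl}-2,2,5a,7-tetramethyldecahydro-1-benzoxepine-3,7-diol
Conditions: Bu4NF, THF, 23 → 50 °C
Reagents that add atoms: none
Why: Fluoride-mediated desilylation should remove both silyl ethers without acid, which the two tertiary alcohols would not tolerate.

Step 19
Reactants: 27 triol from step 18
Product: 28 target
Conditions: Dess–Martin periodinane, NaHCO3, CH2Cl2, 0 → 23 °C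
Reagents that add atoms: none
Why: Dess–Martin oxidation should convert the only secondary alcohol into the oxepanone, the two tertiary alcohols being inert.

**Compound list**

1 | (S)-(+)-linalool, (3S)-3,7-dimethylocta-1,6-dien-3-ol | C=C[C@@](C)(O)CCC=C(C)C | starting material
2 | (S)-1-methylcyclopent-2-en-1-ol | O[C@]1(C)C=CCC1 | intermediate
3 | (S)-1-methylcyclopent-2-en-1-yl 2-methylpropanoate | CC(C)C(=O)O[C@]1(C)C=CCC1 | intermediate
4 | silyl ketene acetal of 3 | CC(C)=C(O[Si](C)(C)C)O[C@]1(C)C=CCC1 | intermediate (not isolated)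
5 | trimethylsilyl 2-methyl-2-[(1R)-3-methylcyclopent-2-en-1-yl]propanoate | C[Si](C)(C)OC(=O)C(C)(C)[C@@H]1CCC(C)=C1 | intermediate (not isolated)
6 | 2-methyl-2-[(1R)-3-methylcyclopent-2-en-1-yl]propan-1-ol | OCC(C)(C)[C@@H]1CCC(C)=C1 | intermediate
7 | 2-methyl-2-[(1R)-3-methylcyclopent-2-en-1-yl]propanal | O=CC(C)(C)[C@@H]1CCC(C)=C1 | intermediate
8 | methyl (2Z)-2,4-dimethyl-4-[(1R)-3-methylcyclopent-2-en-1-yl]pent-2-enoate | COC(=O)/C(C)=C\C(C)(C)[C@@H]1CCC(C)=C1 | intermediate
9 | (2Z)-2,4-dimethyl-4-[(1R)-3-methylcyclopent-2-en-1-yl]pent-2-enoic acid | OC(=O)/C(C)=C\C(C)(C)[C@@H]1CCC(C)=C1 | intermediate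
10 | acid chloride of 9 | ClC(=O)/C(C)=C\C(C)(C)[C@@H]1CCC(C)=C1 | intermediate (not isolated)
11 | (3Z)-1-diazo-3,5-dimethyl-5-[(1R)-3-methylcyclopent-2-en-1-yl]hex-3-en-2-one | [N-]=[N+]=CC(=O)/C(C)=C\C(C)(C)[C@@H]1CCC(C)=C1 | intermediate
12 | tricyclic cyclopropyl enone (13 less water; cyclopropane C1–C8–C8a on the face of the C3a–C4 bond) | CC1=CC(C)(C)[C@@H]2CC[C@]3(C)[C@H](C1=O)[C@H]23 | intermediate
13 | (1R,3aR,8aR)-1-hydroxy-1,4,4,6-tetramethyl-2,3,3a,4,8,8a-hexahydroazulen-7(1H)-one | CC1=CC(C)(C)[C@@H]2CC[C@@](C)(O)[C@@H]2CC1=O | intermediate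
14 | (1R,3aR,8aR)-1,4,4,6-tetramethyl-1-(triethylsilyloxy)-2,3,3a,4,8,8a-hexahydroazulen-7(1H)-one | CC1=CC(C)(C)[C@@H]2CC[C@@](C)(O[Si](CC)(CC)CC)[C@@H]2CC1=O | intermediate
15 | (1R,3aR,7S,8aR)-1,4,4,6-tetramethyl-1-(triethylsilyloxy)-1,2,3,3a,4,7,8,8a-octahydroazulen-7-ol | CC1=CC(C)(C)[C@@H]2CC[C@@](C)(O[Si](CC)(CC)CC)[C@@H]2C[C@@H]1O | intermediate
16 | vinyl ether of 15 | CC1=CC(C)(C)[C@@H]2CC[C@@](C)(O[Si](CC)(CC)CC)[C@@H]2C[C@@H]1OC=C | intermediate (not isolated)
17 | 2-[(1R,3aR,5S,8aR)-1,4,4,6-tetramethyl-1-(triethylsilyloxy)-1,2,3,3a,4,5,8,8a-octahydroazulen-5-yl]acetaldehyde | CC1=CC[C@@H]2[C@@H](CC[C@@]2(C)O[Si](CC)(CC)CC)C(C)(C)[C@H]1CC=O | intermediate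
18 | (E)-geranylacetone, (5E)-6,10-dimethylundeca-5,9-dien-2-one | CC(=O)CC/C=C(\C)CCC=C(C)C | starting material
19 | 4-[(2R,3R)-3-{2-[(2R)-3,3-dimethyloxiran-2-yl]ethyl}-3-methyloxiran-2-yl]butan-2-one | CC(=O)CC[C@H]1O[C@]1(C)CC[C@H]1OC1(C)C | intermediate
20 | lithium enolate of 19 (methyl side) | [Li+].[O-]C(=C)CC[C@H]1O[C@]1(C)CC[C@H]1OC1(C)C | intermediate (not isolated)
21 | diethyl keto phosphonite (trivalent phosphorus analogue of 22) | CCOP(OCC)CC(=O)CC[C@H]1O[C@]1(C)CC[C@H]1OC1(C)C | intermediate (not isolated)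
22 | diethyl {4-[(2R,3R)-3-{2-[(2R)-3,3-dimethyloxiran-2-yl]ethyl}-3-methyloxiran-2-yl]-2-oxobutyl}phosphonate | CCOP(=O)(OCC)CC(=O)CC[C@H]1O[C@]1(C)CC[C@H]1OC1(C)C | intermediate
23 | (4E)-1-[(2R,3R)-3-{2-[(2R)-3,3-dimethyloxiran-2-yl]ethyl}-3-methyloxiran-2-yl]-6-[(1R,3aR,5S,8aR)-1,4,4,6-tetramethyl-1-(triethylsilyloxy)-1,2,3,3a,4,5,8,8a-octahydroazulen-5-yl]hex-4-en-3-one | CC1=CC[C@@H]2[C@@H](CC[C@@]2(C)O[Si](CC)(CC)CC)C(C)(C)[C@H]1C/C=C/C(=O)CC[C@H]1O[C@]1(C)CC[C@H]1OC1(C)C | intermediate
24 | (Z)-triethylsilyl enol ether of the saturated ketone from 23 | CC1=CC[C@@H]2[C@@H](CC[C@@]2(C)O[Si](CC)(CC)CC)C(C)(C)[C@H]1CC/C=C(\O[Si](CC)(CC)CC)CC[C@H]1O[C@]1(C)CC[C@H]1OC1(C)C | intermediate (not isolated)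
25 | (3R,5aR,6R,9aR)-2,2,5a-trimethyl-6-{2-[(1R,3aR,5S,8aR)-1,4,4,6-tetramethyl-1-(triethylsilyloxy)-1,2,3,3a,4,5,8,8a-octahydroazulen-5-yl]ethyl}-3-(trimethylsilyloxy)octahydro-1-benzoxepin-7(2H)-one | CC1=CC[C@@H]2[C@@H](CC[C@@]2(C)O[Si](CC)(CC)CC)C(C)(C)[C@H]1CC[C@@H]1[C@@]2(C)CC[C@@H](O[Si](C)(C)C)C(C)(C)O[C@@H]2CCC1=O | intermediate
26 | (3R,5aR,6R,7S,9aR)-2,2,5a,7-tetramethyl-6-{2-[(1R,3aR,5S,8aR)-1,4,4,6-tetramethyl-1-(triethylsilyloxy)-1,2,3,3a,4,5,8,8a-octahydroazulen-5-yl]ethyl}-3-(trimethylsilyloxy)decahydro-1-benzoxepin-7-ol | CC1=CC[C@@H]2[C@@H](CC[C@@]2(C)O[Si](CC)(CC)CC)C(C)(C)[C@H]1CC[C@@H]1[C@@]2(C)CC[C@@H](O[Si](C)(C)C)C(C)(C)O[C@@H]2CC[C@]1(C)O | intermediate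
27 | (3R,5aR,6R,7S,9aR)-6-{2-[(1R,3aR,5S,8aR)-1-hydroxy-1,4,4,6-tetramethyl-1,2,3,3a,4,5,8,8a-octahydroazulen-5-yl]ethyl}-2,2,5a,7-tetramethyldecahydro-1-benzoxepine-3,7-diol | CC1=CC[C@@H]2[C@@H](CC[C@@]2(C)O)C(C)(C)[C@H]1CC[C@@H]1[C@@]2(C)CC[C@@H](O)C(C)(C)O[C@@H]2CC[C@]1(C)O | intermediate
28 | (5aR,6R,7S,9aR)-7-hydroxy-6-{2-[(1R,3aR,5S,8aR)-1-hydroxy-1,4,4,6-tetramethyl-1,2,3,3a,4,5,8,8a-octahydroazulen-5-yl]ethyl}-2,2,5a,7-tetramethyloctahydro-1-benzoxepin-3(2H)-one | CC1=CC[C@@H]2[C@@H](CC[C@@]2(C)O)C(C)(C)[C@H]1CC[C@@H]1[C@@]2(C)CCC(=O)C(C)(C)O[C@@H]2CC[C@]1(C)O | target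

**Summary**

Total step count: 19. Longest linear sequence: 17 steps (steps 1–12, then 15–19).

**Steps most likely to fail**

Step 16. The hindered, trisubstituted enol ether may capture the epoxonium ion too slowly, so that premature ether formation by the wrong ring size, or cyclisation onto the internal epoxide first, competes on a precious late intermediate. The fallback runs the cascade on the simple fragment and joins the halves afterwards. It sets out from 19 (and uses 17) and returns at 25. Compound 19 is converted with LiN(iPr)2 and tBuMe2SiCl into its kinetic tert-butyldimethylsilyl enol ether F1. Me3SiOTf with 2,6-di-tert-butyl-4-methylpyridine should cyclise this to the side-chain-free bicyclic ketone F2. Dehydrogenation with IBX can only go toward C8–C9, because C5a has no hydrogen, and gives the enone F3. Kinetic α′-deprotonation at C6 with LiN(iPr)2 and aldol addition to 17 gives the β-hydroxy enone F4. Dehydration with Martin sulfurane gives the cross-conjugated dienone F5. Double conjugate reduction with [(Ph3P)CuH]6 and PhSiH3, then equilibration at C6, gives 25.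

Step 8. The carbenoid may dimerise, insert into C–H bonds or undergo Wolff rearrangement faster than it closes the seven-membered ring. The fallback replaces the carbene by an anionic ring closure. It sets out from 9 and returns at 13. MeLi (two equivalents) converts 9 into the Z-methyl ketone F6. mCPBA epoxidises the electron-rich ring alkene on the face opposite the side chain to give the epoxy enone F7. The kinetic methyl enolate (KN(SiMe3)2) then opens the epoxide at its secondary carbon from the tether face (7-exo, intramolecular epoxide alkylation), giving 13 directly with the same cis fusion and carbinol configuration.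

Step 9. Proton loss from the tertiary cation may outrun capture by water, or the cyclopropane may cleave with eroded regiochemistry. The fallback accepts the elimination and installs the oxygen afterwards. It sets out from 12 and returns at 13. TsOH in benzene isomerises 12 to the ring alkene F8. mCPBA epoxidises it from the convex face, chemoselectively over the enone, to give the epoxide F9. LiBHEt3 opens the epoxide at the secondary carbon and reduces the ketone, giving the diol F10. MnO2 re-oxidises the allylic alcohol to 13.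

Further compounds
F1 | step 16 | tert-butyldimethylsilyl enol ether of 19 (methyl side) | C=C(O[Si](C)(C)C(C)(C)C)CC[C@H]1O[C@]1(C)CC[C@H]1OC1(C)C
F2 | step 16 | (3R,5aR,9aR)-2,2,5a-trimethyl-3-(trimethylsilyloxy)octahydro-1-benzoxepin-7(2H)-one | O=C1CC[C@H]2OC(C)(C)[C@H](O[Si](C)(C)C)CC[C@]2(C)C1
F3 | step 16 | (3R,5aR,9aR)-2,2,5a-trimethyl-3-(trimethylsilyloxy)-3,4,5,5a,6,9a-hexahydro-1-benzoxepin-7(2H)-one (C8=C9 enone) | O=C1C=C[C@H]2OC(C)(C)[C@H](O[Si](C)(C)C)CC[C@]2(C)C1
F4 | step 16 | aldol adduct of F3 (C6) with 17, mixture at C6 and the carbinol carbon | CC1=CC[C@@H]2[C@@H](CC[C@@]2(C)O[Si](CC)(CC)CC)C(C)(C)[C@H]1CC(O)C1[C@@]2(C)CC[C@@H](O[Si](C)(C)C)C(C)(C)O[C@@H]2C=CC1=O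
F5 | step 16 | cross-conjugated dienone from F4 (C6 alkylidene, C8=C9) | CC1=CC[C@@H]2[C@@H](CC[C@@]2(C)O[Si](CC)(CC)CC)C(C)(C)[C@H]1CC=C1[C@@]2(C)CC[C@@H](O[Si](C)(C)C)C(C)(C)O[C@@H]2C=CC1=O
F6 | step 8 | (3Z)-3,5-dimethyl-5-[(1R)-3-methylcyclopent-2-en-1-yl]hex-3-en-2-one | CC(=O)/C(C)=C\C(C)(C)[C@@H]1CCC(C)=C1
F7 | step 8 | epoxide of F6 at the ring alkene, oxygen trans to the side chain | CC(=O)/C(C)=C\C(C)(C)[C@@H]1CC[C@@]2(C)O[C@@H]12
F8 | step 9 | (3aR,8aR)-1,4,4,6-tetramethyl-3,3a,4,8a-tetrahydroazulen-7(8H)-one (C1=C2 alkene) | CC1=CC(C)(C)[C@@H]2CC=C(C)[C@@H]2CC1=O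
F9 | step 9 | 1,2-epoxide of F8 on the face of the ring-fusion hydrogens | CC1=CC(C)(C)[C@@H]2C[C@H]3O[C@@]3(C)[C@@H]2CC1=O
F10 | step 9 | (1R,3aR,8aR)-1,4,4,6-tetramethyl-1,2,3,3a,4,7,8,8a-octahydroazulene-1,7-diol, mixture at C7 | CC1=CC(C)(C)[C@@H]2CC[C@@](C)(O)[C@@H]2CC1O
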